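**Retrosynthetic overview**
1. Target 18 is an all-cis 2,3,3a,7a-tetrahydro-5H-furo[3,2-b]pyran-5-one. Its ring oxygen O1, C2, the side-chain alkene and the benzoate carbon form an (E)-1,4-dioxygenated but-2-ene, O1–C2–CH=CH–CH(OBz). That is the signature of a 1,4-oxidation of a 1,3-diene, and O1 sits on C7a of the lactone ring, five atoms from the diene terminus.
2. Key disconnection: the O1–C2 bond and the benzoate C–O bond together, by palladium-catalysed 1,4-oxybenzoyloxylation of dienyl diol lactone 16. This makes the tetrahydrofuran ring, two stereocentres, the E-alkene and the benzoate in one step.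
3. 16 comes from vinyl iodide 12 and vinylstannane 15 (from (R)-but-3-yn-2-ol) by a copper-mediated Stille-type coupling.
4. The lactone ring of 12 comes from ring-closing metathesis of acrylate 10. Its stereocentres come from alkoxyallylboration of aldehyde 6, made from (S)-glyceraldehyde acetonide by Takai iodo-olefination.
5. Ring order: dihydropyranone first (step 8), tetrahydrofuran last (step 13).

Key step: step 13

Remark: 1, 7 and 13 are taken as commercial; the η3-allylpalladium intermediate 17 is drawn in its SMILES as the σ-allyl form with the metal on the distal carbon.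

Step 1
Reactants: 1 (4S)-2,2-dimethyl-1,3-dioxolane-4-carbaldehyde
Product: 2 (4R)-4-[(E)-2-iodoethenyl]-2,2-dimethyl-1,3-dioxolane
Conditions: CrCl2 (6 equiv), CHI3 (2 equiv), THF, 0 °C to rt
Reagents that add atoms: iodoform IC(I)I
Why: Takai iodo-olefination, in which the geminal dichromium carbenoid adds to the aldehyde and eliminates to the (E)-iodoalkene under non-basic conditions that leave the α-stereocentre untouched.

Step 2
Reactants: 2 (4R)-4-[(E)-2-iodoethenyl]-2,2-dimethyl-1,3-dioxolane
Product: 3 (2R,3E)-4-iodobut-3-ene-1,2-diol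
Conditions: 1 M aq. HCl, THF, rt
Reagents that add atoms: none
Why: Acid-catalysed acetal hydrolysis, to which the iodoalkene is inert.

Step 3
Reactants: 3 (2R,3E)-4-iodobut-3-ene-1,2-diol
Product: 4 (2R,3E)-1,2-bis[(tert-butyldimethylsilyl)oxy]-4-iodobut-3-ene
Conditions: TBSCl (2.5 equiv), imidazole, DMF, rt
Reagents that add atoms: tert-butyldimethylsilyl chloride CC(C)(C)[Si](C)(C)Cl
Why: Standard silylation of both hydroxyls.

Step 4
Reactants: 4 (2R,3E)-1,2-bis[(tert-butyldimethylsilyl)oxy]-4-iodobut-3-ene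
Product: 5 (2R,3E)-2-[(tert-butyldimethylsilyl)oxy]-4-iodobut-3-en-1-ol
Conditions: HF·pyridine, pyridine, THF, 0 °C
Reagents that add atoms: none
Why: Selective desilylation, since the unhindered primary silyl ether is cleaved much faster than the secondary allylic one.

Step 5
Reactants: 5 (2R,3E)-2-[(tert-butyldimethylsilyl)oxy]-4-iodobut-3-en-1-ol
Product: 6 (2R,3E)-2-[(tert-butyldimethylsilyl)oxy]-4-iodobut-3-enal
Conditions: Dess–Martin periodinane, NaHCO3, CH2Cl2, 0 °C; used crude at once
Reagents that add atoms: none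
Why: Dess–Martin oxidation under buffered, base-free conditions should avoid enolisation of the sensitive α-silyloxy β,γ-unsaturated aldehyde.

Step 6
Reactants: 6 (2R,3E)-2-[(tert-butyldimethylsilyl)oxy]-4-iodobut-3-enal; 7 3-(methoxymethoxy)prop-1-ene
Product: 9 (3R,4S,5R,6E)-5-[(tert-butyldimethylsilyl)oxy]-7-iodo-3-(methoxymethoxy)hepta-1,6-dien-4-ol, via diisopinocampheylborinate ester 8 (not isolated)
Conditions: 7, s-BuLi, THF, −78 °C; (−)-Ipc2BOMe; BF3·OEt2; then 6, −78 °C; NaOH, H2O2, 0 °C
Reagents that add atoms: none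
Why: Brown (Z)-γ-alkoxyallylboration through a chair transition state, where the (Z)-borane gives the 3,4-syn pair and the isopinocampheyl groups derived from (+)-α-pinene direct attack to the Si face of the aldehyde, which is also its Felkin face (matched case), giving the 4,5-anti relation.

Step 7
Reactants: 9 (3R,4S,5R,6E)-5-[(tert-butyldimethylsilyl)oxy]-7-iodo-3-(methoxymethoxy)hepta-1,6-dien-4-ol
Product: 10 (3R,4S,5R,6E)-5-[(tert-butyldimethylsilyl)oxy]-7-iodo-3-(methoxymethoxy)hepta-1,6-dien-4-yl prop-2-enoate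
Conditions: acryloyl chloride, i-Pr2NEt, CH2Cl2, −20 to 0 °C
Reagents that add atoms: acryloyl chloride C=CC(=O)Cl
Why: Acylation of the only free hydroxyl.

Step 8
Reactants: 10 (3R,4S,5R,6E)-5-[(tert-butyldimethylsilyl)oxy]-7-iodo-3-(methoxymethoxy)hepta-1,6-dien-4-yl prop-2-enoate
Product: 11 (5R,6S)-6-[(1R,2E)-1-[(tert-butyldimethylsilyl)oxy]-3-iodoprop-2-en-1-yl]-5-(methoxymethoxy)-5,6-dihydro-2H-pyran-2-one
Conditions: second-generation Grubbs catalyst (5 mol%), CH2Cl2 (5 mM), 40 °C
Reagents that add atoms: none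
Why: Ring-closing metathesis, in which ruthenium loads on the terminal vinyl group and closes onto the acrylate to the six-membered (Z)-lactone, while the iodoalkene is a poor partner because its turnover would need an iodomethylidene ruthenium species.

Step 9
Reactants: 11 (5R,6S)-6-[(1R,2E)-1-[(tert-butyldimethylsilyl)oxy]-3-iodoprop-2-en-1-yl]-5-(methoxymethoxy)-5,6-dihydro-2H-pyran-2-one
Product: 12 (5R,6S)-5-hydroxy-6-[(1R,2E)-1-hydroxy-3-iodoprop-2-en-1-yl]-5,6-dihydro-2H-pyran-2-one
Conditions: TFA/CH2Cl2/H2O (5:5:1), 0 °C to rt; NaHCO3 work-up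
Reagents that add atoms: none
Why: Acid hydrolysis of the methoxymethyl acetal and the silyl ether, chosen because the lactone and the iodoalkene tolerate acid whereas base would open or translactonise the ring.

Step 10
Reactants: 13 (R)-but-3-yn-2-ol
Product: 14 (2R,3E)-4-(tributylstannyl)but-3-en-2-ol
Conditions: Bu3SnH, PdCl2(PPh3)2 (2 mol%), THF, 0 °C to rt; chromatographic removal of the internal stannane
Reagents that add atoms: tributyltin hydride CCCC[SnH](CCCC)CCCC
Why: Palladium-catalysed syn-hydrostannation of the terminal alkyne should give mainly the (E)-β-stannane.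

Step 11
Reactants: 14 (2R,3E)-4-(tributylstannyl)but-3-en-2-ol
Product: 15 (2R,3E)-4-(tributylstannyl)but-3-en-2-yl acetate
Conditions: Ac2O, pyridine, DMAP (cat.), CH2Cl2, 0 °C to rt
Reagents that add atoms: acetic anhydride CC(=O)OC(C)=O
Why: Standard acetylation with retention at the carbinol carbon.

Step 12
Reactants: 12 (5R,6S)-5-hydroxy-6-[(1R,2E)-1-hydroxy-3-iodoprop-2-en-1-yl]-5,6-dihydro-2H-pyran-2-one; 15 (2R,3E)-4-(tributylstannyl)but-3-en-2-yl acetate
Product: 16 (5R,6R)-6-[(1R,2E,4E,6R)-6-(acetyloxy)-1-hydroxyhepta-2,4-dien-1-yl]-5-hydroxy-5,6-dihydro-2H-pyran-2-one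
Conditions: copper thiophene-2-carboxylate CuO2CC4H3S (CuTC, 1.5 equiv), NMP, 0 °C to rt, dark
Reagents that add atoms: none
Why: Liebeskind-type copper-mediated Stille coupling joins the two alkenyl partners with retention of both geometries under neutral, palladium-free conditions, so the allylic acetate is not ionised.

Step 13
Reactants: 16 (5R,6R)-6-[(1R,2E,4E,6R)-6-(acetyloxy)-1-hydroxyhepta-2,4-dien-1-yl]-5-hydroxy-5,6-dihydro-2H-pyran-2-one
Product: 18 (2R,3S,4E)-2-(acetyloxy)-5-[(2S,3R,3aR,7aR)-3-hydroxy-5-oxo-2,3,3a,7a-tetrahydro-5H-furo[3,2-b]pyran-2-yl]pent-4-en-3-yl benzoate, via allylpalladium chloride complex 17 (not isolated)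
Conditions: Pd(OAc)2 (10 mol%), LiCl (20 mol%), PhCO2Li (2 equiv), PhCO2H (5 equiv), p-benzoquinone (2 equiv), acetone, 20 °C
Reagents that add atoms: benzoic acid O=C(O)c1ccccc1
Why: Divalent palladium binds the (2′E,4′E)-diene and the ring 5-hydroxyl attacks the proximal diene terminus C-2′ anti to the metal, forming the ether bond and the syn,syn-(η3-allyl)palladium chloride 17; benzoate then attacks the distal allyl carbon C-5′ from outside, again anti to palladium, and benzoquinone reoxidises the zerovalent palladium released. The closest known reaction type is the intramolecular palladium-catalysed 1,4-oxyacyloxylation of conjugated dienes carrying a tethered hydroxyl, in its catalytic-chloride variant. The tetrahydrofuran ring closes in the 5-exo-trig mode. The new ring stereocentre (C2 of the furopyranone) is controlled by the free allylic 1′-hydroxyl, which should take the inside position on the reacting alkene (the preference known from kinetic halo-etherification of 3-hydroxy-4-alkenols) and so place the side chain cis to it; the benzoate carbon is controlled by the mechanism, because the anti/anti sequence on an (E,E)-diene is an overall syn 1,4-addition, and the E-alkene follows from the syn,syn-allyl. The step needs three selectivities: benzoate attack at the allyl terminus remote from the ring oxygen (favoured by the deactivating ring C–O bond and the crowded concave face), reaction at the diene and not the lactone alkene (the enoate is electron-poor), and external benzoate delivery (catalytic chloride blocks carboxylate coordination to palladium).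

**Compound list**
1 | (4S)-2,2-dimethyl-1,3-dioxolane-4-carbaldehyde ((S)-glyceraldehyde acetonide) | CC1(C)OC[C@@H](C=O)O1 | starting material
2 | (4R)-4-[(E)-2-iodoethenyl]-2,2-dimethyl-1,3-dioxolane | CC1(C)OC[C@@H](/C=C/I)O1 | intermediate
3 | (2R,3E)-4-iodobut-3-ene-1,2-diol | OC[C@H](O)/C=C/I | intermediate
4 | (2R,3E)-1,2-bis[(tert-butyldimethylsilyl)oxy]-4-iodobut-3-ene | CC(C)(C)[Si](C)(C)OC[C@H](O[Si](C)(C)C(C)(C)C)/C=C/I | intermediate
5 | (2R,3E)-2-[(tert-butyldimethylsilyl)oxy]-4-iodobut-3-en-1-ol | OC[C@H](O[Si](C)(C)C(C)(C)C)/C=C/I | intermediate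
6 | (2R,3E)-2-[(tert-butyldimethylsilyl)oxy]-4-iodobut-3-enal | O=C[C@H](O[Si](C)(C)C(C)(C)C)/C=C/I | intermediate
7 | 3-(methoxymethoxy)prop-1-ene (allyl methoxymethyl ether) | C=CCOCOC | starting material
8 | diisopinocampheylborinate ester of 9 | C=C[C@@H](OCOC)[C@H](OB([C@H]1[C@H](C)[C@H]2C[C@@H](C1)C2(C)C)[C@H]1[C@H](C)[C@H]2C[C@@H](C1)C2(C)C)[C@H](O[Si](C)(C)C(C)(C)C)/C=C/I | intermediate (not isolated)
9 | (3R,4S,5R,6E)-5-[(tert-butyldimethylsilyl)oxy]-7-iodo-3-(methoxymethoxy)hepta-1,6-dien-4-ol | C=C[C@@H](OCOC)[C@H](O)[C@H](O[Si](C)(C)C(C)(C)C)/C=C/I | intermediate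
10 | (3R,4S,5R,6E)-5-[(tert-butyldimethylsilyl)oxy]-7-iodo-3-(methoxymethoxy)hepta-1,6-dien-4-yl prop-2-enoate | C=C[C@@H](OCOC)[C@H](OC(=O)C=C)[C@H](O[Si](C)(C)C(C)(C)C)/C=C/I | intermediate
11 | (5R,6S)-6-[(1R,2E)-1-[(tert-butyldimethylsilyl)oxy]-3-iodoprop-2-en-1-yl]-5-(methoxymethoxy)-5,6-dihydro-2H-pyran-2-one | I/C=C/[C@@H](O[Si](C)(C)C(C)(C)C)[C@H]1OC(=O)C=C[C@H]1OCOC | intermediate
12 | (5R,6S)-5-hydroxy-6-[(1R,2E)-1-hydroxy-3-iodoprop-2-en-1-yl]-5,6-dihydro-2H-pyran-2-one | I/C=C/[C@@H](O)[C@H]1OC(=O)C=C[C@H]1O | intermediate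
13 | (R)-but-3-yn-2-ol | C#C[C@@H](C)O | starting material
14 | (2R,3E)-4-(tributylstannyl)but-3-en-2-ol | C[C@@H](O)/C=C/[Sn](CCCC)(CCCC)CCCC | intermediate
15 | (2R,3E)-4-(tributylstannyl)but-3-en-2-yl acetate | CC(=O)O[C@H](C)/C=C/[Sn](CCCC)(CCCC)CCCC | intermediate
16 | (5R,6R)-6-[(1R,2E,4E,6R)-6-(acetyloxy)-1-hydroxyhepta-2,4-dien-1-yl]-5-hydroxy-5,6-dihydro-2H-pyran-2-one | CC(=O)O[C@H](C)/C=C/C=C/[C@@H](O)[C@H]1OC(=O)C=C[C@H]1O | intermediate
17 | (η3-allyl)palladium chloride complex of the cyclised ether, drawn as σ-allyl | CC(=O)O[C@H](C)[C@@H](/C=C/[C@@H]1O[C@@H]2C=CC(=O)O[C@@H]2[C@@H]1O)[Pd]Cl | intermediate (not isolated)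
18 | (2R,3S,4E)-2-(acetyloxy)-5-[(2S,3R,3aR,7aR)-3-hydroxy-5-oxo-2,3,3a,7a-tetrahydro-5H-furo[3,2-b]pyran-2-yl]pent-4-en-3-yl benzoate (CNP0151877.1) | CC(=O)O[C@H](C)[C@H](/C=C/[C@@H]1O[C@@H]2C=CC(=O)O[C@@H]2[C@@H]1O)OC(=O)c1ccccc1 | target

**Step count and risks**
Total steps: 13. Longest linear sequence: 11 (steps 1–9, 12, 13).

Steps most likely to fail:

1. Step 13. The ether ring may close on the wrong face of the diene, leaving the side chain on the convex face. Benzoate may also attack the allyl carbon next to the ring, and the diene may be consumed by Diels–Alder addition to benzoquinone. The fallback makes each stereocentre by a stereospecific step and sets out from 12 and 14. CuTC coupling of 12 with the free stannyl alcohol 14 should give the dienyl triol F1. Sharpless epoxidation (Ti(OiPr)4, D-(−)-diisopropyl tartrate, t-BuOOH, −20 °C) is matched for the (R)-methyl carbinol and mismatched for the ring-side carbinol, and should give the erythro 4′,5′-epoxide F2. Pd(PPh3)4 in THF then opens the vinyl epoxide with inversion and the 5-hydroxyl attacks the allyl terminus anti to zerovalent-palladium-derived metal (net syn 1,4-opening), giving the tetrahydrofuran triol F3. Lipase acetylation (Novozym 435, vinyl acetate) of the (R)-methyl carbinol gives the monoacetate F4. Benzoylation of the allylic side-chain hydroxyl (BzCl, collidine, −40 °C), which is far less hindered than the ring hydroxyl, returns to the route at 18.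

2. Step 6. The α-silyloxy β,γ-unsaturated aldehyde may enolise or its double bond may migrate during the allylboration, and reagent control may be incomplete. The fallback sets out from 6 and uses substrate control in an open transition state: (Z)-1-(methoxymethoxy)-3-(tributylstannyl)prop-1-ene with BF3·OEt2 in CH2Cl2 at −78 °C. This Lewis-acid-promoted γ-alkoxyallylstannane addition is non-basic, gives the syn diol ether pair and follows the Felkin preference of the α-silyloxy aldehyde, so it returns directly at 9.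

3. Step 8. The ruthenium carbene may engage the iodoalkene (cyclopentene formation and catalyst death) in place of the acrylate. The fallback avoids metathesis and sets out from 9. Silylation (TESOTf, 2,6-lutidine) gives the triethylsilyl ether F5. Dihydroxylation and cleavage of the terminal vinyl group (OsO4 cat., NMO; NaIO4) gives the aldehyde F6. Ando (Z)-selective Horner–Wadsworth–Emmons reaction with ethyl (di-o-tolylphosphono)acetate (NaI, DBU, THF, −78 to 0 °C) gives the (Z)-enoate F7. Mild acid (PPTS, MeOH) removes the triethylsilyl group and the freed hydroxyl lactonises, returning at 11.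

**Further compounds**
F1 | step 13 | (5R,6R)-6-[(1R,2E,4E,6R)-1,6-dihydroxyhepta-2,4-dien-1-yl]-5-hydroxy-5,6-dihydro-2H-pyran-2-one | C[C@@H](O)/C=C/C=C/[C@@H](O)[C@H]1OC(=O)C=C[C@H]1O
F2 | step 13 | (5R,6R)-5-hydroxy-6-[(1R,2E)-1-hydroxy-3-[(2R,3R)-3-[(1R)-1-hydroxyethyl]oxiran-2-yl]prop-2-en-1-yl]-5,6-dihydro-2H-pyran-2-one | C[C@@H](O)[C@H]1O[C@@H]1/C=C/[C@@H](O)[C@H]2OC(=O)C=C[C@H]2O
F3 | step 13 | (2S,3R,3aR,7aR)-2-[(1E,3S,4R)-3,4-dihydroxypent-1-en-1-yl]-3-hydroxy-2,3,3a,7a-tetrahydro-5H-furo[3,2-b]pyran-5-one | C[C@@H](O)[C@@H](O)/C=C/[C@@H]1O[C@@H]2C=CC(=O)O[C@@H]2[C@@H]1O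
F4 | step 13 | (2R,3S,4E)-3-hydroxy-5-[(2S,3R,3aR,7aR)-3-hydroxy-5-oxo-2,3,3a,7a-tetrahydro-5H-furo[3,2-b]pyran-2-yl]pent-4-en-2-yl acetate | CC(=O)O[C@H](C)[C@@H](O)/C=C/[C@@H]1O[C@@H]2C=CC(=O)O[C@@H]2[C@@H]1O
F0 | step 6 | none | none
F5 | step 8 | (3R,4S,5R,6E)-5-[(tert-butyldimethylsilyl)oxy]-7-iodo-3-(methoxymethoxy)-4-[(triethylsilyl)oxy]hepta-1,6-diene | C=C[C@@H](OCOC)[C@H](O[Si](CC)(CC)CC)[C@H](O[Si](C)(C)C(C)(C)C)/C=C/I
F6 | step 8 | (2S,3S,4R,5E)-4-[(tert-butyldimethylsilyl)oxy]-6-iodo-2-(methoxymethoxy)-3-[(triethylsilyl)oxy]hex-5-enal | O=C[C@@H](OCOC)[C@H](O[Si](CC)(CC)CC)[C@H](O[Si](C)(C)C(C)(C)C)/C=C/I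
F7 | step 8 | ethyl (2Z,4R,5S,6R,7E)-6-[(tert-butyldimethylsilyl)oxy]-8-iodo-4-(methoxymethoxy)-5-[(triethylsilyl)oxy]octa-2,7-dienoate | CCOC(=O)/C=C\[C@@H](OCOC)[C@H](O[Si](CC)(CC)CC)[C@H](O[Si](C)(C)C(C)(C)C)/C=C/I
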